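Compound numbers 1–33 are fixed by the steps below and are used throughout. Carbon locants C1–C15 are those of the germacrane skeleton: C1 ketone, C2=C3 in ring A, C3–O–C10 ether, C4=C5 with C15 on C4, C6 lactone carbinol, C7, C8 ester carbinol, C9, quaternary C10 with C14, and C11–C13 in the lactone.

## Analysis of the target

The target 33 is a furanoheliangolide-type germacranolide. Its ten-membered carbocycle (ring B, C1–C10) is bridged by an ether oxygen between C3 and C10, so that O, C10, C1(=O), C2 and C3 form a 3(2H)-furanone (ring A). Ring B is fused at C6/C7 to an α-methylene-γ-butyrolactone (ring C: O–C6, C7, C11=C13, C12=O). C4=C5 is Z and carries the C15 hydroxymethyl group, C8 carries an (E)-crotonate and C10 a methyl group. There are four stereocentres: the contiguous triad C6 (S), C7 (S), C8 (R), with H6 and H7 trans on the lactone and the C8 oxygen anti to C6 along the C9–C8–C7–C11 zigzag, and the quaternary C10 (R), which is insulated from the triad by the C9 methylene. The methylene lactone and the crotonate are Michael acceptors, the C6–O bond is allylic, and the furanone is a cross-conjugated vinylogous ester, so the late steps must avoid strong base and nucleophiles. The hard part is the strained bridged ring B, which holds C2=C3 trans and C4=C5 cis within the ring, next to a stereotriad on the lactone. The strategy rests on one feature: C1(=O)–C2=C3–O–C10 is the cyclodehydrated form of a C1/C3 1,3-diketone with a tertiary hydroxyl on C10. Because C10 is quaternary, a C1 aldehyde has no α-hydrogen, and C1–C2 is an aldol bond between that aldehyde and the enolate of a C3 ketone.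

## Retrosynthetic reasoning

**Ring A, C3–O bond.** Adding water across the enol ether of 33 and capping the two hydroxyls leads back to the ten-membered 1,3-diketone 30 (C10 triethylsilyl ether, C15 tert-butyldiphenylsilyl ether, TBDPS). This removes the bridge and the ring-B-trans C2=C3 bond, which are the main sources of strain. In the forward direction the tertiary silyl ether must leave first, so that the C10 hydroxyl closes onto C3 and dehydrates before the C15 hydroxyl is free to attack C1. This is why C15 carries the slow-cleaving TBDPS group.

**Ring B, C1–C2 bond.** Diketone 30 comes from β-hydroxy ketone 29 by oxidation, and 29 is opened at C1–C2 to the bromomethyl enone–aldehyde 27. The cut is made here because the aldehyde on quaternary C10 can neither enolise nor epimerise, and because the one new stereocentre (C1) is erased by the oxidation. A cut at C6–C7 or C7–C8 would instead put the creation of the stereotriad into the macrocyclisation. The forward reaction is a samarium-mediated Reformatsky-type aldol that must reduce only the C–Br bond and close the ring faster than it oligomerises.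

**C3–C4 bond and the C2 bromide.** The α-bromo ketone of 27 is unveiled last, from the 2-ethoxydiene 26 by electrophilic bromination in water. Diene 26 comes from the Z vinyl iodide 24 and the tin reagent 25 by cross-coupling. This avoids any enolisation next to the acidic C6–H and carries the C4=C5 geometry in a configurationally stable vinyl iodide.

**Functional-group adjustments on the seco chain.** The C1 aldehyde of 24 comes from the primary silyl ether of bis-silyl ether 23 by oxidative desilylation. Compound 23 comes from diol 22, and 22 from acetonide 21, which keeps C1–OH and C10–OH masked together through the fragment union. Crotonate 21 is the ester of alcohol 19 with acid 20.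

**C7–C8 bond.** Alcohol 19 is cut between C7 and C8 into bromomethyl butenolide 13 and aldehyde 17. In 13 the C6 substituent on C7 is held trans to C13 by the ring. An allyl metal of this E-type geometry adds through a chair to give the 7,8-anti adduct, and it attacks anti to the C6 substituent to give the 6,7-trans lactone. Both relationships are those of the target, and the exocyclic methylene appears in the same step. A cut at C6–C7 was rejected because it needs an acyclic allyl metal whose C7 substituent is cis to the metal-bearing carbon. That geometry favours the syn adduct and hence the cis lactone.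

**C10 from the chiral pool.** Aldehyde 17 comes from alcohol 16, acetonide of triol 15, which is the reduction product of acid 14. The R configuration of 14 is that of C10 in the target, and no step touches it.

**Butenolide 13.** The C7=C11 bond is cut by ring-closing metathesis to ester 12, made from dienol 9 and acid 10. The Z vinyl iodide of 9 comes from propargylic alcohol 7 by hydroxyl-directed trans-hydroalumination and iodination, which places iodine on C4 cis to C6. Alcohol 7 is obtained by enzymatic resolution of racemic acetate 6, which is assembled at C5–C6 from alkyne 2 and enal 3. Alkyne 2 is the silyl ether of 1.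

## Alternatives that were turned down

**Alternative 1:** Ring B and the ring A skeleton would arise together by an anionic oxy-Cope rearrangement of a fused six/five bicycle. The C3–C8 bond is cut and C10–C1 is formed. In the forward step KH with 18-crown-6 generates the C8 alkoxide of the 1,5-diene C10=C9–C8–C3–C2=C1, and the [3,3] shift gives the bridged C8 ketone A1.
- For: ring expansion avoids the entropic cost of an end-to-end ten-membered closure, and the quaternary C10 and the ether bridge are made in one concerted step from a rigid precursor. On ease of ring formation it is stronger than the chosen route.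
- Against: A1 is far from the target. C1 is an ether at the alcohol level, C8 is a ketone that must be reduced with the correct facial selectivity in a flexible ring, and C7 carries only a protected hydroxyethyl chain. The lactone, its methylene and the crotonate would still need about eight to ten steps. C7 is α and the C6 silyloxy group is β to the new C8 carbonyl, so epimerisation and β-elimination threaten under the strongly basic conditions. The C10 configuration depends on a chair/boat preference and on the enol ether geometry.
- Comparison: the chosen route closes the ring with every stereocentre and oxidation level in place and is two steps from the target afterwards.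

**Alternative 2:** Ring B would arise by two-carbon expansion of an eight-membered enone. An alkynyl ether on the C10 oxygen (C3≡C4) adds across C2=C5 under AgN(SO2CF3)2, forming C2–C3 and C4–C5. The cyclobutene then opens by cleavage of C2–C5 to give A2.
- For: the conrotatory opening of a cis-fused cyclobutene gives a cis,trans-diene, which is exactly what ring B needs. The polarity of the ynol ether matches the enone. A2 lacks only the methylene and the crotonate. In elegance and in matching the diene geometry it is stronger than the chosen route.
- Against: an alkynyl ether on a tertiary carbon fragments easily by retro-ene loss of ketene. The silver-promoted [2+2] is established for silyl ynol ethers and simple enones, not for a tethered alkyl ynol ether and a medium-ring enone, so the key step would go beyond known chemistry. The eight-membered enone with a trans-lactone and three stereocentres is about as hard to make as the ten-membered ring. After the key step the methylene would have to be installed through a lactone enolate in the presence of the base-sensitive furanone.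
- Comparison: the chosen route relies only on known reaction types and brings in the methylene lactone without strong base.

**Alternative 3:** Ring B would be closed at C7–C8 by an intramolecular Barbier reaction. CrCl2 turns the C13 bromide of a bromomethyl butenolide into an allylchromium, which adds through C7 to a C8 aldehyde with ring A already in place, giving A3.
- For: this is the most economical plan. Ring closure, C7, C8 and the methylene lactone come in one step, the preformed furanone and the Z alkene preorganise the chain, and A3 is two steps from the target. It equals the chosen route in steps after ring closure and is stronger in stereocentres set per step.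
- Against: C7 and C8 must be set inside a transition state that is constrained by the forming bridged ring, where the chair that delivers anti/trans in the open case may not be reachable, and a wrong diastereomer cannot be corrected. The seco aldehyde has α-hydrogens at C9 and a β-oxygen on C10 that is a vinylogous carboxylate, so ring A can open by elimination. The furanone has to be carried through installation of the allylic bromide.
- Comparison: the chosen route uses the same butenolide allylation between two separate fragments (step 10), where the unconstrained chair sets C7 and C8 from C6. It moves the ring closure to C1–C2, where the aldehyde is non-enolisable and the new stereocentre does not matter.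

Key step: step 17

Assumption: 29 is carried on as whichever C1 epimer or mixture forms, because step 18 turns C1 into a carbonyl. In the iodides 13, 19 and 21–24 the C6 descriptor is R only because iodine raises the priority of the C5 branch; the spatial arrangement is that of 6S in the target.

## Steps

Step 1
Reactants: 1 prop-2-yn-1-ol
Product: 2 tert-butyl(diphenyl)(prop-2-yn-1-yloxy)silane
Conditions: TBDPSCl, imidazole, CH2Cl2, 0 °C to rt
Reagents that add atoms: tert-butyl(chloro)diphenylsilane CC(C)(C)[Si](Cl)(c1ccccc1)c1ccccc1
Why: Silylation of a primary alcohol; TBDPS is chosen for the future C15 oxygen because it must survive aqueous acid in step 12 and be the last silyl group to leave in step 19.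

Step 2
Reactants: 2 tert-butyl(diphenyl)(prop-2-yn-1-yloxy)silane; 3 acrolein
Product: 6 racemic 6-{[tert-butyl(diphenyl)silyl]oxy}hex-1-en-4-yn-3-yl acetate, via lithium acetylide 4 (not isolated), via lithium alkoxide 5 (not isolated)
Conditions: n-BuLi, THF, −78 °C; acrolein, −78 °C; Ac2O, −78 °C to rt
Reagents that add atoms: acetic anhydride CC(=O)OC(C)=O
Why: Deprotonation of the terminal alkyne and 1,2-addition of the acetylide to the enal form the C5–C6 bond; trapping the alkoxide with the anhydride gives the racemic acetate needed for the enzymatic resolution in the same flask.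

Step 3
Reactants: 6 racemic 6-{[tert-butyl(diphenyl)silyl]oxy}hex-1-en-4-yn-3-yl acetate
Product: 7 (3R)-6-{[tert-butyl(diphenyl)silyl]oxy}hex-1-en-4-yn-3-ol
Conditions: Novozym 435 (immobilised Candida antarctica lipase B), n-BuOH, MTBE, 35 °C, stopped near 50% conversion
Reagents that add atoms: none
Why: Lipase-catalysed enantioselective alcoholysis (kinetic resolution); by the Kazlauskas rule, with the long silyloxypropynyl arm as the large group and vinyl as the medium group, the R acetate should be cleaved faster, so 7 is released while the S enantiomer of 6 stays acetylated and is removed by chromatography. The configuration of 7 is to be confirmed by Mosher ester analysis before going on.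

Step 4
Reactants: 7 (3R)-6-{[tert-butyl(diphenyl)silyl]oxy}hex-1-en-4-yn-3-ol
Product: 9 (3R,4Z)-6-{[tert-butyl(diphenyl)silyl]oxy}-5-iodohexa-1,4-dien-3-ol, via cyclic alkenylalanate 8 (not isolated)
Conditions: NaAlH2(OCH2CH2OMe)2, THF, 0 °C to rt; I2, THF, −78 to 0 °C
Reagents that add atoms: iodine II
Why: Hydroxyl-directed trans-hydroalumination of the propargylic alcohol delivers hydride to C5 and aluminium to C4 in the five-membered alanate 8, and iodinolysis with retention gives the vinyl iodide with iodine cis to C6, which fixes the Z geometry of C4=C5. The silyl ether oxygen cannot direct and the vinyl group is inert.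

Step 5
Reactants: 9 (3R,4Z)-6-{[tert-butyl(diphenyl)silyl]oxy}-5-iodohexa-1,4-dien-3-ol; 10 2-(bromomethyl)prop-2-enoic acid
Product: 12 (3R,4Z)-6-{[tert-butyl(diphenyl)silyl]oxy}-5-iodohexa-1,4-dien-3-yl 2-(bromomethyl)prop-2-enoate, via acid chloride 11 (not isolated)
Conditions: 10, (COCl)2, DMF (cat.), CH2Cl2, 0 °C to rt, evaporate; then 9, iPr2NEt, CH2Cl2, −40 to 0 °C
Reagents that add atoms: none
Why: Acylation of the secondary alcohol by the preformed acid chloride; a hindered amine and no nucleophilic catalyst are used so that the allylic bromide of the acrylate is not displaced, and C6 is not touched.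

Step 6
Reactants: 12 (3R,4Z)-6-{[tert-butyl(diphenyl)silyl]oxy}-5-iodohexa-1,4-dien-3-yl 2-(bromomethyl)prop-2-enoate
Product: 13 (5R)-3-(bromomethyl)-5-[(1Z)-3-{[tert-butyl(diphenyl)silyl]oxy}-2-iodoprop-1-en-1-yl]furan-2(5H)-one
Conditions: second-generation Hoveyda–Grubbs catalyst (5 mol%), toluene (0.01 M), 80 °C
Reagents that add atoms: none
Why: Ring-closing olefin metathesis between the terminal vinyl group and the 1,1-disubstituted acrylate forms C7=C11 and the butenolide, as is known for methacrylates of allylic alcohols; the trisubstituted iodoalkene and the allylic bromide are not substrates for the ruthenium carbene, and loss of ethene drives the closure.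

Step 7
Reactants: 14 (R)-citramalic acid
Product: 15 (2R)-2-methylbutane-1,2,4-triol
Conditions: BH3·SMe2, B(OMe)3, THF, 0 °C to rt; MeOH
Reagents that add atoms: none
Why: Borane reduces both carboxylic acids to primary alcohols and leaves the tertiary carbinol alone, so the R configuration of the future C10 comes unchanged from the chiral pool.

Step 8
Reactants: 15 (2R)-2-methylbutane-1,2,4-triol
Product: 16 2-[(4R)-2,2,4-trimethyl-1,3-dioxolan-4-yl]ethan-1-ol
Conditions: 2,2-dimethoxypropane, TsOH·H2O (cat.), acetone, rt
Reagents that add atoms: 2,2-dimethoxypropane COC(C)(C)OC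
Why: Acid-catalysed transketalisation under thermodynamic control; the five-membered dioxolane across the 1,2-diol (future C1 and C10 oxygens) is favoured over the six-membered alternative, which leaves the future C8 hydroxyl free.

Step 9
Reactants: 16 2-[(4R)-2,2,4-trimethyl-1,3-dioxolan-4-yl]ethan-1-ol
Product: 17 2-[(4R)-2,2,4-trimethyl-1,3-dioxolan-4-yl]acetaldehyde
Conditions: (COCl)2, DMSO, CH2Cl2, −78 °C; Et3N, −78 to 0 °C
Reagents that add atoms: none
Why: Swern oxidation of the primary alcohol at low temperature keeps the acetonide and avoids β-elimination of the β-alkoxy aldehyde.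

Step 10
Reactants: 13 (5R)-3-(bromomethyl)-5-[(1Z)-3-{[tert-butyl(diphenyl)silyl]oxy}-2-iodoprop-1-en-1-yl]furan-2(5H)-one; 17 2-[(4R)-2,2,4-trimethyl-1,3-dioxolan-4-yl]acetaldehyde
Product: 19 (4S,5R)-5-[(1Z)-3-{[tert-butyl(diphenyl)silyl]oxy}-2-iodoprop-1-en-1-yl]-4-{(1R)-1-hydroxy-2-[(4R)-2,2,4-trimethyl-1,3-dioxolan-4-yl]ethyl}-3-methylideneoxolan-2-one, via allylzinc bromide 18 (not isolated)
Conditions: Zn dust, THF/sat. aq. NH4Cl (3:1), 0 °C to rt
Reagents that add atoms: none
Why: Zinc-mediated Barbier allylation: zinc inserts into the allylic C–Br bond and 18 adds through C7 with allylic transposition, forming C7–C8 and unveiling the exocyclic methylene. The aldehyde approaches the butenolide face opposite the C6 substituent (6,7-trans lactone), and a six-membered chair transition state with the ring-locked E-type allyl unit and an equatorial aldehyde residue gives the 7,8-anti adduct, that is 7S,8R. The vinyl iodide and the acetonide are inert in buffered aqueous THF.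

Step 11
Reactants: 19 the C8 alcohol from step 10; 20 (2E)-but-2-enoic acid
Product: 21 (1R)-1-[(2R,3S)-2-[(1Z)-3-{[tert-butyl(diphenyl)silyl]oxy}-2-iodoprop-1-en-1-yl]-4-methylidene-5-oxooxolan-3-yl]-2-[(4R)-2,2,4-trimethyl-1,3-dioxolan-4-yl]ethyl (2E)-but-2-enoate
Conditions: DCC, DMAP (cat.), CH2Cl2, 0 °C to rt
Reagents that add atoms: none
Why: Steglich esterification of the secondary C8 alcohol; a low DMAP loading at 0 °C limits deconjugation of the crotonyl group and conjugate addition to the methylene lactone, and acylation removes the hydroxyl that could translactonise onto C12.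

Step 12
Reactants: 21 the C8 crotonate acetonide
Product: 22 the C8 crotonate with free C1 and C10 hydroxyls (6R,7S,8R,10R; C4 iodide; C15 TBDPS ether)
Conditions: AcOH/H2O (4:1), 40 °C
Reagents that add atoms: none
Why: Acid hydrolysis of the ketal; the TBDPS ether, both esters and the vinyl iodide tolerate aqueous acetic acid, and acyl migration to a tertiary hydroxyl is slow under acid.

Step 13
Reactants: 22 the C1,C10 diol
Product: 23 the C1,C10 bis(triethylsilyl) ether of 22
Conditions: TESOTf, 2,6-lutidine, CH2Cl2, −78 to 0 °C
Reagents that add atoms: triethylsilyl trifluoromethanesulfonate CC[Si](CC)(CC)OS(=O)(=O)C(F)(F)F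
Why: A silyl triflate with a hindered pyridine base silylates both the primary and the tertiary hydroxyl without touching the acceptor alkenes.

Step 14
Reactants: 23 the bis(triethylsilyl) ether
Product: 24 the C1 aldehyde with C10 triethylsilyl ether (6R,7S,8R,10R; C4 iodide; C8 crotonate; C15 TBDPS ether)
Conditions: (COCl)2, DMSO, CH2Cl2, −78 to −30 °C; Et3N, −78 to 0 °C
Reagents that add atoms: none
Why: Under Swern conditions a primary triethylsilyl ether is cleaved by the chlorosulfonium reagent and oxidised directly to the aldehyde, while the tertiary triethylsilyl ether and the TBDPS ether stay; the aldehyde has no α-hydrogen, so the amine cannot epimerise it.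

Step 15
Reactants: 24 the vinyl iodide aldehyde; 25 tributyl(1-ethoxyethenyl)stannane
Product: 26 the 2-ethoxy-1,3-diene in which C4 carries the 1-ethoxyethenyl group (6S,7S,8R,10R)
Conditions: Pd(PPh3)4 (10 mol%), CuI (20 mol%), DMF, 40 °C
Reagents that add atoms: none
Why: Copper-accelerated Stille coupling of the vinyl iodide with the α-alkoxyvinylstannane forms C3–C4 with retention, so C3 stays cis to C6; oxidative addition of zerovalent palladium to the C–I bond is faster than ionisation of the allylic lactone.

Step 16
Reactants: 26 the 2-ethoxy-1,3-diene
Product: 27 the seco bromomethyl enone–aldehyde (C2 bromide; C3 ketone; Z C4=C5; methylene lactone; C8 crotonate; C10 triethylsilyl ether; C1 aldehyde; C15 TBDPS ether; 6S,7S,8R,10R)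
Conditions: NBS, THF/H2O (4:1), 0 °C
Reagents that add atoms: N-bromosuccinimide O=C1CCC(=O)N1Br; water O
Why: Electrophilic bromination of the enol ether terminus C2 gives an oxocarbenium ion that water captures, and loss of ethanol unveils the bromomethyl ketone without any enolisation, so the Z enone and C6 are not put at risk. The electron-poor alkenes do not react with the bromonium source.

Step 17
Reactants: 27 the seco bromomethyl enone–aldehyde
Product: 29 the ten-membered C1 carbinol C3 ketone (ring B closed; C10 triethylsilyl ether; C15 TBDPS ether; 6S,7S,8R,10R; C1 either epimer), via samarium enolate 28 (not isolated)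
Conditions: SmI2 (2.2 equiv), THF, −78 °C, slow addition of 27 to a final 0.002 M; sat. aq. NH4Cl at −78 °C
Reagents that add atoms: none
Why: Two single-electron transfers from SmI2 break the C2–Br bond and give the enolate 28 of trivalent samarium, a reduction that at −78 °C is much faster than that of the aldehyde, the enone, the crotonate or the methylene lactone. The oxophilic metal binds the C1 aldehyde oxygen and C2 adds to C1 through a six-membered chelate; the closest known reaction type is the SmI2-mediated intramolecular Reformatsky (aldol) reaction of α-halo ketones with aldehydes, which has been used for medium and large rings. Ring B closes as a ten-membered ring in a 10-(enolendo)-exo-trig aldol mode. The one new stereocentre, C1, is set under substrate control by the chelate and the ring conformation but need not be controlled, because step 18 removes it. The step needs chemoselectivity and cyclisation over oligomerisation or protonation of the enolate. These are secured by the fast reduction of the α-bromo ketone, by the neopentyl aldehyde on quaternary C10 that can be neither deprotonated nor epimerised, by the silyl cap on the only hydroxyl, by the Z C4=C5 bond and the trans-lactone that turn the chain, and by high dilution. The enolate is a 2-metalloxy-1,3-diene and is not conjugated to C6, so it cannot expel the C6 carboxylate.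

Step 18
Reactants: 29 the ten-membered β-hydroxy ketone
Product: 30 the ten-membered C1,C3 diketone (C10 triethylsilyl ether; C15 TBDPS ether; 6S,7S,8R,10R)
Conditions: Dess–Martin periodinane, NaHCO3, CH2Cl2, 0 °C to rt
Reagents that add atoms: none
Why: Periodinane oxidation of a β-hydroxy ketone to the 1,3-diketone under buffered, non-basic conditions; both C1 epimers converge on 30.

Step 19
Reactants: 30 the ten-membered C1,C3 diketone
Product: 33 the target CNP0225232.1 (6S,7S,8R,10R; Z C4=C5), via hydroxy diketone 31 (not isolated), via silylated furanone 32 (not isolated)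
Conditions: HF·pyridine, pyridine, THF, 0 °C to rt
Reagents that add atoms: none
Why: HF·pyridine cleaves the tertiary triethylsilyl ether first; the freed C10 hydroxyl of 31 adds to the C3 carbonyl as a five-membered hemiketal and acid-catalysed dehydration gives the 3(2H)-furanone 32. The slower cleavage of the primary TBDPS ether then frees the C15 hydroxyl, which can no longer compete for C1.

## Compound list

1 | prop-2-yn-1-ol | C#CCO | starting material
2 | tert-butyl(diphenyl)(prop-2-yn-1-yloxy)silane | C#CCO[Si](c1ccccc1)(c1ccccc1)C(C)(C)C | intermediate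
3 | acrolein (prop-2-enal) | C=CC=O | starting material
4 | lithium acetylide of 2 | [Li]C#CCO[Si](c1ccccc1)(c1ccccc1)C(C)(C)C | intermediate
5 | lithium alkoxide, racemic lithium 6-{[tert-butyl(diphenyl)silyl]oxy}hex-1-en-4-yn-3-olate | [Li]OC(C=C)C#CCO[Si](c1ccccc1)(c1ccccc1)C(C)(C)C | intermediate
6 | racemic 6-{[tert-butyl(diphenyl)silyl]oxy}hex-1-en-4-yn-3-yl acetate | CC(=O)OC(C=C)C#CCO[Si](c1ccccc1)(c1ccccc1)C(C)(C)C | intermediate
7 | (3R)-6-{[tert-butyl(diphenyl)silyl]oxy}hex-1-en-4-yn-3-ol | C=C[C@@H](O)C#CCO[Si](c1ccccc1)(c1ccccc1)C(C)(C)C | intermediate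
8 | cyclic alkenylalanate, sodium salt (five-membered O–Al–C4=C5–C6 ring, two 2-methoxyethoxy ligands on aluminium) | [Na+].COCCO[Al-]1(OCCOC)O[C@H](C=C)C=C1CO[Si](c2ccccc2)(c2ccccc2)C(C)(C)C | intermediate
9 | (3R,4Z)-6-{[tert-butyl(diphenyl)silyl]oxy}-5-iodohexa-1,4-dien-3-ol | C=C[C@@H](O)/C=C(\I)CO[Si](c1ccccc1)(c1ccccc1)C(C)(C)C | intermediate
10 | 2-(bromomethyl)prop-2-enoic acid | C=C(CBr)C(=O)O | starting material
11 | 2-(bromomethyl)prop-2-enoyl chloride | C=C(CBr)C(=O)Cl | intermediate
12 | (3R,4Z)-6-{[tert-butyl(diphenyl)silyl]oxy}-5-iodohexa-1,4-dien-3-yl 2-(bromomethyl)prop-2-enoate | C=C[C@@H](OC(=O)C(=C)CBr)/C=C(\I)CO[Si](c1ccccc1)(c1ccccc1)C(C)(C)C | intermediate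
13 | (5R)-3-(bromomethyl)-5-[(1Z)-3-{[tert-butyl(diphenyl)silyl]oxy}-2-iodoprop-1-en-1-yl]furan-2(5H)-one | O=C1O[C@@H](/C=C(\I)CO[Si](c2ccccc2)(c2ccccc2)C(C)(C)C)C=C1CBr | intermediate
14 | (R)-citramalic acid, (2R)-2-hydroxy-2-methylbutanedioic acid | C[C@@](O)(CC(=O)O)C(=O)O | starting material
15 | (2R)-2-methylbutane-1,2,4-triol | C[C@@](O)(CCO)CO | intermediate
16 | 2-[(4R)-2,2,4-trimethyl-1,3-dioxolan-4-yl]ethan-1-ol | C[C@@]1(CCO)COC(C)(C)O1 | intermediate
17 | 2-[(4R)-2,2,4-trimethyl-1,3-dioxolan-4-yl]acetaldehyde | C[C@@]1(CC=O)COC(C)(C)O1 | intermediate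
18 | allylzinc bromide from 13 (zinc on C13) | O=C1O[C@@H](/C=C(\I)CO[Si](c2ccccc2)(c2ccccc2)C(C)(C)C)C=C1C[Zn]Br | intermediate
19 | (4S,5R)-5-[(1Z)-3-{[tert-butyl(diphenyl)silyl]oxy}-2-iodoprop-1-en-1-yl]-4-{(1R)-1-hydroxy-2-[(4R)-2,2,4-trimethyl-1,3-dioxolan-4-yl]ethyl}-3-methylideneoxolan-2-one | I/C(CO[Si](c1ccccc1)(c1ccccc1)C(C)(C)C)=C\[C@@H]2OC(=O)C(=C)[C@H]2[C@H](O)C[C@]3(C)COC(C)(C)O3 | intermediate
20 | (2E)-but-2-enoic acid, (E)-crotonic acid | C/C=C/C(=O)O | starting material
21 | (1R)-1-[(2R,3S)-2-[(1Z)-3-{[tert-butyl(diphenyl)silyl]oxy}-2-iodoprop-1-en-1-yl]-4-methylidene-5-oxooxolan-3-yl]-2-[(4R)-2,2,4-trimethyl-1,3-dioxolan-4-yl]ethyl (2E)-but-2-enoate | I/C(CO[Si](c1ccccc1)(c1ccccc1)C(C)(C)C)=C\[C@@H]2OC(=O)C(=C)[C@H]2[C@H](OC(=O)/C=C/C)C[C@]3(C)COC(C)(C)O3 | intermediate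
22 | C8 crotonate with free C1 and C10 hydroxyls (6R,7S,8R,10R; C4 iodide; C15 TBDPS ether) | I/C(CO[Si](c1ccccc1)(c1ccccc1)C(C)(C)C)=C\[C@@H]2OC(=O)C(=C)[C@H]2[C@H](OC(=O)/C=C/C)C[C@@](C)(O)CO | intermediate
23 | C1,C10 bis(triethylsilyl) ether of 22 | I/C(CO[Si](c1ccccc1)(c1ccccc1)C(C)(C)C)=C\[C@@H]2OC(=O)C(=C)[C@H]2[C@H](OC(=O)/C=C/C)C[C@@](C)(O[Si](CC)(CC)CC)CO[Si](CC)(CC)CC | intermediate
24 | C1 aldehyde with C10 triethylsilyl ether (6R,7S,8R,10R; C4 iodide; C8 crotonate; C15 TBDPS ether) | I/C(CO[Si](c1ccccc1)(c1ccccc1)C(C)(C)C)=C\[C@@H]2OC(=O)C(=C)[C@H]2[C@H](OC(=O)/C=C/C)C[C@@](C)(O[Si](CC)(CC)CC)C=O | intermediate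
25 | tributyl(1-ethoxyethenyl)stannane | CCCC[Sn](CCCC)(CCCC)C(=C)OCC | starting material
26 | 2-ethoxy-1,3-diene, C4 carrying the 1-ethoxyethenyl group (6S,7S,8R,10R) | C=C(OCC)/C(CO[Si](c1ccccc1)(c1ccccc1)C(C)(C)C)=C\[C@@H]2OC(=O)C(=C)[C@H]2[C@H](OC(=O)/C=C/C)C[C@@](C)(O[Si](CC)(CC)CC)C=O | intermediate
27 | seco bromomethyl enone–aldehyde (6S,7S,8R,10R) | BrCC(=O)/C(CO[Si](c1ccccc1)(c1ccccc1)C(C)(C)C)=C\[C@@H]2OC(=O)C(=C)[C@H]2[C@H](OC(=O)/C=C/C)C[C@@](C)(O[Si](CC)(CC)CC)C=O | intermediate
28 | samarium enolate of 27 (C2=C3–O–SmI2) | C=C(O[Sm](I)I)/C(CO[Si](c1ccccc1)(c1ccccc1)C(C)(C)C)=C\[C@@H]2OC(=O)C(=C)[C@H]2[C@H](OC(=O)/C=C/C)C[C@@](C)(O[Si](CC)(CC)CC)C=O | intermediate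
29 | ten-membered C1 carbinol C3 ketone (6S,7S,8R,10R; C1 either epimer) | C=C1C(=O)O[C@H]2/C=C(/CO[Si](c3ccccc3)(c3ccccc3)C(C)(C)C)C(=O)CC(O)[C@@](C)(C[C@@H](OC(=O)/C=C/C)[C@H]12)O[Si](CC)(CC)CC | intermediate
30 | ten-membered C1,C3 diketone (6S,7S,8R,10R; C10 triethylsilyl ether; C15 TBDPS ether) | C=C1C(=O)O[C@H]2/C=C(/CO[Si](c3ccccc3)(c3ccccc3)C(C)(C)C)C(=O)CC(=O)[C@@](C)(C[C@@H](OC(=O)/C=C/C)[C@H]12)O[Si](CC)(CC)CC | intermediate
31 | hydroxy diketone, 30 without the C10 silyl group | C=C1C(=O)O[C@H]2/C=C(/CO[Si](c3ccccc3)(c3ccccc3)C(C)(C)C)C(=O)CC(=O)[C@@](C)(C[C@@H](OC(=O)/C=C/C)[C@H]12)O | intermediate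
32 | silylated furanone, the C15 TBDPS ether of the target | C=C1C(=O)O[C@H]2/C=C(/CO[Si](c4ccccc4)(c4ccccc4)C(C)(C)C)C3=CC(=O)[C@@](C)(C[C@@H](OC(=O)/C=C/C)[C@H]12)O3 | intermediate
33 | CNP0225232.1 (6S,7S,8R,10R; 4Z) | C=C1C(=O)O[C@H]2/C=C(/CO)C3=CC(=O)[C@@](C)(C[C@@H](OC(=O)/C=C/C)[C@H]12)O3 | target

## Step count and least certain steps

Total: 19 steps. Longest linear sequence: 16 steps (steps 1–6, then 10–19); the second branch is steps 7–9.

**Step 17 (key step).** The samarium enolate may react with the aldehyde of a second molecule (oligomerisation) or be protonated before it cyclises (plain reduction to the methyl ketone), because the ten-membered transition state is strained. Excess reductant may also reduce the product enone with loss of the C6 carboxylate. Fallback: set out from 26 and use its enol ether itself as the nucleophile. Under high dilution with Me2AlCl in CH2Cl2 at −78 °C, the C2 terminus of the 2-ethoxydiene adds to the Lewis-acid-activated C1 aldehyde in an intramolecular Mukaiyama-type (carbonyl-ene) aldol addition. Aqueous acidic work-up hydrolyses the resulting enol ether to the C3 ketone, which returns to the route at 29. No reducing metal is involved and no new compound arises on this path (entry F0).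

**Step 10.** In the aqueous medium the addition may pass partly through an open instead of a cyclic transition state, which would erode the 7,8-anti selectivity. The zinc alkoxide at C8 may also attack C12 and translactonise. Fallback: set out from 13 and convert the allylic bromide with bis(pinacolato)diboron and Pd2(dba)3 into the allylboronate F1. Add F1 to 17 with Sc(OTf)3 catalysis in CH2Cl2 at −78 to 0 °C. Allylboration runs through a closed chair and the boron alkoxide is not nucleophilic, and work-up returns to the route at 19.

**Step 6.** Ring closure onto the hindered, electron-poor 1,1-disubstituted alkene may be slow, so that dimerisation at the vinyl group, catalyst decay or side reactions of the allylic bromide take over. Fallback: set out from 9 and esterify it with 2-{[tert-butyl(dimethyl)silyl]oxymethyl}prop-2-enoic acid (DCC, DMAP) to the ester F2, which has no allylic halide. Close F2 by metathesis to the silyloxymethyl butenolide F3, then turn the primary silyl ether directly into the bromide with Ph3PBr2 in CH2Cl2. The TBDPS ether reacts much more slowly, and the route is rejoined at 13.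

**Step 3.** The enzyme may discriminate poorly between the two unsaturated arms, or turn over slowly because of the bulky silyl group, so that 7 is obtained in low enantiomeric purity. Fallback: set out from 6 and cleave all of the acetate (K2CO3, MeOH) to the racemic alcohol F4. Resolve F4 by Sharpless kinetic resolution with Ti(OiPr)4, D-(−)-diisopropyl tartrate and t-BuOOH (0.6 equiv) over 4 Å sieves in CH2Cl2 at −20 °C. The S enantiomer is consumed by epoxidation of its vinyl group to the erythro epoxy alcohol F5, and the unreacted R enantiomer is 7, where the route is rejoined.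

**Step 14.** Oxidative cleavage of the neopentyl-type primary silyl ether may be incomplete, or the tertiary silyl ether may be lost at the temperature that the cleavage needs. Fallback: set out from 22 and oxidise only the primary hydroxyl with TEMPO (cat.) and PhI(OAc)2 in CH2Cl2 to the hydroxy aldehyde F6. Silylate the tertiary hydroxyl of F6 with TESOTf and 2,6-lutidine at −78 °C, which returns to the route at 24.

## Further compounds

F0 | step 17 | none | none
F1 | step 10 | allylboronate, (5R)-5-[(1Z)-3-{[tert-butyl(diphenyl)silyl]oxy}-2-iodoprop-1-en-1-yl]-3-[(4,4,5,5-tetramethyl-1,3,2-dioxaborolan-2-yl)methyl]furan-2(5H)-one | O=C1O[C@@H](/C=C(\I)CO[Si](c2ccccc2)(c2ccccc2)C(C)(C)C)C=C1CB3OC(C)(C)C(C)(C)O3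
F2 | step 6 | ester, (3R,4Z)-6-{[tert-butyl(diphenyl)silyl]oxy}-5-iodohexa-1,4-dien-3-yl 2-({[tert-butyl(dimethyl)silyl]oxy}methyl)prop-2-enoate | C=C[C@@H](OC(=O)C(=C)CO[Si](C)(C)C(C)(C)C)/C=C(\I)CO[Si](c1ccccc1)(c1ccccc1)C(C)(C)C
F3 | step 6 | silyloxymethyl butenolide, (5R)-3-({[tert-butyl(dimethyl)silyl]oxy}methyl)-5-[(1Z)-3-{[tert-butyl(diphenyl)silyl]oxy}-2-iodoprop-1-en-1-yl]furan-2(5H)-one | O=C1O[C@@H](/C=C(\I)CO[Si](c2ccccc2)(c2ccccc2)C(C)(C)C)C=C1CO[Si](C)(C)C(C)(C)C
F4 | step 3 | racemic alcohol, racemic 6-{[tert-butyl(diphenyl)silyl]oxy}hex-1-en-4-yn-3-ol | C=CC(O)C#CCO[Si](c1ccccc1)(c1ccccc1)C(C)(C)C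
F5 | step 3 | erythro epoxy alcohol, (1R)-4-{[tert-butyl(diphenyl)silyl]oxy}-1-[(2S)-oxiran-2-yl]but-2-yn-1-ol | O[C@@H]([C@@H]1CO1)C#CCO[Si](c1ccccc1)(c1ccccc1)C(C)(C)C
F6 | step 14 | hydroxy aldehyde, C1 aldehyde with free C10 hydroxyl (6R,7S,8R,10R; C4 iodide; C8 crotonate; C15 TBDPS ether) | I/C(CO[Si](c1ccccc1)(c1ccccc1)C(C)(C)C)=C\[C@@H]2OC(=O)C(=C)[C@H]2[C@H](OC(=O)/C=C/C)C[C@@](C)(O)C=O
A1 | alternative 1 | oxygen-bridged ten-membered C8 ketone with quaternary C10, C1 p-methoxybenzyl ether, C6 triethylsilyl ether, C15 TBDPS ether and a 2-silyloxyethyl chain on C7 | CC[Si](CC)(CC)O[C@H]1/C=C(/CO[Si](c3ccccc3)(c3ccccc3)C(C)(C)C)C2=C[C@@H](OCc3ccc(OC)cc3)[C@@](C)(CC(=O)[C@@H]1CCO[Si](C)(C)C(C)(C)C)O2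
A2 | alternative 2 | bridged furanone–diene lactone without the C11 methylene, C8 triethylsilyl ether, C15 tert-butyldimethylsilyl ether | C1C(=O)O[C@H]2/C=C(/CO[Si](C)(C)C(C)(C)C)C3=CC(=O)[C@@](C)(C[C@@H](O[Si](CC)(CC)CC)[C@H]12)O3
A3 | alternative 3 | C8 alcohol of the complete ring system, C15 tert-butyldimethylsilyl ether | C=C1C(=O)O[C@H]2/C=C(/CO[Si](C)(C)C(C)(C)C)C3=CC(=O)[C@@](C)(C[C@@H](O)[C@H]12)O3
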